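**Retrosynthetic overview**
- The only ring formed is the furan ring, made first and fully aromatic: oxidative annulation of phenol 1 with β-keto ester 2 gives benzofuran 4.
- Key disconnection is C2–H/C3–H: both stereocentres come from one enantioselective, dearomatising hydrogenation of the flat, achiral benzofuran 6 (the triacetate of 4) to cis-7.
- The C5 side chain is attached after the reduction, by Heck reaction of bromide 7 with methyl acrylate 8, so the cinnamate never sees H2.
- Endgame: methoxide removes the three acetates and equilibrates C3 (cis to trans) to give the target, which is (2R,3R) and trans by CIP analysis of the given SMILES.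

The facial sense of the new Ir-catalysed hydrogenation in Step 3 is not known for this substrate class; whichever ligand antipode delivers (2R,3S)-7 in a test run is used.

**Route**

Step 1
Reactants: 1 4-bromo-2-methoxyphenol (4-bromoguaiacol, 1.0 equiv); 2 methyl 3-(3,4-dimethoxyphenyl)-3-oxopropanoate (1.5 equiv)
Product: 4 methyl 5-bromo-2-(3,4-dimethoxyphenyl)-7-methoxy-1-benzofuran-3-carboxylate, via C-arylated keto ester 3 (not isolated)
Conditions: FeCl3·6H2O (10 mol%), (t-BuO)2 (2 equiv), ClCH2CH2Cl, 100 °C, sealed tube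
Reagents that add atoms: none
Why: Fe-catalysed oxidative (cross-dehydrogenative) coupling of the only free ortho C–H of the phenol (para blocked by Br) with the α-C–H of the Fe-chelated β-keto ester, followed by cyclodehydration of the phenol OH onto the aryl ketone, gives the 2-aryl-3-carboxylate benzofuran regiochemistry; no stereocentre is formed.

Step 2
Reactants: 4 methyl 5-bromo-2-(3,4-dimethoxyphenyl)-7-methoxy-1-benzofuran-3-carboxylate
Product: 6 methyl 7-acetoxy-5-bromo-2-(3,4-diacetoxyphenyl)-1-benzofuran-3-carboxylate, via triphenol 5 (not isolated)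
Conditions: BBr3 (5 equiv), CH2Cl2, −78 → 0 °C; MeOH quench, 0 → 40 °C, concentrate; then Ac2O (6 equiv), pyridine, DMAP (5 mol%), rt
Reagents that add atoms: acetic anhydride, CC(=O)OC(C)=O
Why: BBr3 demethylates the three aryl methyl ethers at the robust aromatic benzofuran stage while the conjugated methyl ester survives at ≤0 °C (the HBr/MeOH quench re-esterifies any acid), and DMAP-catalysed peracetylation of the crude air-sensitive triphenol gives a crystalline substrate whose protecting groups tolerate hydrogenation and Heck coupling and fall off under the final methoxide conditions; no stereocentre is formed.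

Step 3
Reactants: 6 methyl 7-acetoxy-5-bromo-2-(3,4-diacetoxyphenyl)-1-benzofuran-3-carboxylate
Product: 7 methyl (2R,3S)-7-acetoxy-5-bromo-2-(3,4-diacetoxyphenyl)-2,3-dihydro-1-benzofuran-3-carboxylate (cis)
Conditions: [Ir(cod)(L*)]BArF (2–3 mol%), H2 (100 bar), CH2Cl2, 60 °C, 24 h; L* = 8-(di-tert-butylphosphinooxy)-2-phenyl-5,6,7,8-tetrahydroquinoline, using the enantiomer that gives (2R,3S)-7
Reagents that add atoms: none
Why: Proposed new method: enantioselective dearomatising hydrogenation of a tetrasubstituted, ester-conjugated benzofuran C2=C3 bond, in which the cationic Ir dihydride binds the least aromatic π-bond of the heteroarene (formally a β-aryloxy-β-aryl acrylate), and migratory insertion then reductive elimination deliver both hydrogens to one face (syn addition, hence cis), so the chiral N,P pocket sets C2 (R) and C3 (S) together by face selection while ArBr, aryl acetates and the benzene rings are inert to this catalyst class; the closest known reaction types are Ir–N,P-catalysed asymmetric hydrogenation of 2- or 3-monosubstituted benzofurans and furans and of tetrasubstituted alkenes.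

Step 4
Reactants: 7 methyl (2R,3S)-7-acetoxy-5-bromo-2-(3,4-diacetoxyphenyl)-2,3-dihydro-1-benzofuran-3-carboxylate; 8 methyl acrylate (2 equiv)
Product: 9 methyl (2R,3S)-7-acetoxy-2-(3,4-diacetoxyphenyl)-5-[(E)-3-methoxy-3-oxoprop-1-en-1-yl]-2,3-dihydro-1-benzofuran-3-carboxylate (cis)
Conditions: Pd2(dba)3 (2.5 mol%), [HP(t-Bu)3]BF4 (10 mol%), Cy2NMe (1.5 equiv), 1,4-dioxane, 50 °C
Reagents that add atoms: none
Why: Mizoroki–Heck reaction of the unhindered, electron-rich aryl bromide under mild bulky-phosphine conditions gives the E-cinnamate by syn-insertion/syn-β-hydride elimination, and the hindered tertiary amine at 50 °C leaves the acetates and both stereocentres untouched.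

Step 5
Reactants: 9 methyl (2R,3S)-7-acetoxy-2-(3,4-diacetoxyphenyl)-5-[(E)-3-methoxy-3-oxoprop-1-en-1-yl]-2,3-dihydro-1-benzofuran-3-carboxylate
Product: 11 methyl (2R,3R)-2-(3,4-dihydroxyphenyl)-7-hydroxy-5-[(E)-3-methoxy-3-oxoprop-1-en-1-yl]-2,3-dihydro-1-benzofuran-3-carboxylate (trans; CNP0529351.1), via cis-triol 10 (not isolated)
Conditions: NaOMe (6 equiv), degassed MeOH, Ar, 0 °C → rt; AcOH quench
Reagents that add atoms: none
Why: Zemplén-type transesterification removes the three aryl acetates, and excess methoxide reversibly enolises the C3 ester (α-aryl, so acidic) so that reprotonation gives the thermodynamically favoured trans isomer (aryl and CO2Me anti) by base-mediated epimerisation, inverting C3 from S to R while C2 (R) is untouched.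

**Compound list**
1 | 4-bromo-2-methoxyphenol (4-bromoguaiacol) | COc1cc(Br)ccc1O | starting material
2 | methyl 3-(3,4-dimethoxyphenyl)-3-oxopropanoate | COC(=O)CC(=O)c1ccc(OC)c(OC)c1 | starting material
3 | methyl 2-(5-bromo-2-hydroxy-3-methoxyphenyl)-3-(3,4-dimethoxyphenyl)-3-oxopropanoate (racemic, labile centre) | COC(=O)C(C(=O)c1ccc(OC)c(OC)c1)c1cc(Br)cc(OC)c1O | intermediate (not isolated)
4 | methyl 5-bromo-2-(3,4-dimethoxyphenyl)-7-methoxy-1-benzofuran-3-carboxylate | COC(=O)c1c(-c2ccc(OC)c(OC)c2)oc2c(OC)cc(Br)cc12 | intermediate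
5 | methyl 5-bromo-2-(3,4-dihydroxyphenyl)-7-hydroxy-1-benzofuran-3-carboxylate | COC(=O)c1c(-c2ccc(O)c(O)c2)oc2c(O)cc(Br)cc12 | intermediate (not isolated)
6 | methyl 7-acetoxy-5-bromo-2-(3,4-diacetoxyphenyl)-1-benzofuran-3-carboxylate | COC(=O)c1c(-c2ccc(OC(C)=O)c(OC(C)=O)c2)oc2c(OC(C)=O)cc(Br)cc12 | intermediate
7 | methyl (2R,3S)-7-acetoxy-5-bromo-2-(3,4-diacetoxyphenyl)-2,3-dihydro-1-benzofuran-3-carboxylate (cis) | Brc1cc(OC(C)=O)c2c(c1)[C@H](C(=O)OC)[C@H](c1ccc(OC(C)=O)c(OC(C)=O)c1)O2 | intermediate
8 | methyl acrylate | C=CC(=O)OC | starting material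
9 | methyl (2R,3S)-7-acetoxy-2-(3,4-diacetoxyphenyl)-5-[(E)-3-methoxy-3-oxoprop-1-en-1-yl]-2,3-dihydro-1-benzofuran-3-carboxylate (cis) | COC(=O)/C=C/c1cc(OC(C)=O)c2c(c1)[C@H](C(=O)OC)[C@H](c1ccc(OC(C)=O)c(OC(C)=O)c1)O2 | intermediate
10 | methyl (2R,3S)-2-(3,4-dihydroxyphenyl)-7-hydroxy-5-[(E)-3-methoxy-3-oxoprop-1-en-1-yl]-2,3-dihydro-1-benzofuran-3-carboxylate (cis; C3 epimer of the target) | COC(=O)/C=C/c1cc(O)c2c(c1)[C@H](C(=O)OC)[C@H](c1ccc(O)c(O)c1)O2 | intermediate (not isolated)
11 | methyl (2R,3R)-2-(3,4-dihydroxyphenyl)-7-hydroxy-5-[(E)-3-methoxy-3-oxoprop-1-en-1-yl]-2,3-dihydro-1-benzofuran-3-carboxylate (trans) | COC(=O)/C=C/c1cc(O)c2c(c1)[C@@H](C(=O)OC)[C@H](c1ccc(O)c(O)c1)O2 | target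

**Totals**
Total step count: 5. Longest linear sequence: 5 steps (1 → 4 → 6 → 7 → 9 → 11); compounds 2 and 8 are bought.

**Three steps most likely to fail, with fallbacks**

Step 3 (highest risk). The tetrasubstituted, ester-conjugated C2=C3 bond may not be reduced, or may be reduced with low ee. The fallback sets out from 6 and comes back at 7, and replaces H2 addition by an enantioselective conjugate hydride transfer: Cu(OAc)2 (5 mol%), DTBM-SEGPHOS (5.5 mol%, antipode chosen as for the Ir ligand), (EtO)2MeSiH (3 equiv), t-BuOH (2 equiv), toluene, 0 °C → rt. L*CuH delivers hydride to C2, the β-carbon of the benzofuran-3-carboxylate, so C2 alone is set by the ligand. The dearomatised copper enolate is then protonated at C3 by t-BuOH from the face anti to the C2 aryl group, which gives cis-7. The C3 selectivity of this protonation is immaterial because Step 5 equilibrates C3. This fallback makes no new compound (F0).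

Step 1. Oxidative homocoupling of the electron-rich guaiacol, or a sluggish reaction caused by the bromine, could lower the yield. The fallback sets out from 1 and comes back at 4, building the same benzofuran by alkyne carbonylation instead of C–H/C–H coupling.
- Ortho-iodination of 1 (NIS, cat. TsOH, MeCN, rt) gives 4-bromo-2-iodo-6-methoxyphenol F1.
- Sonogashira coupling at the C–I bond with commercial 4-ethynyl-1,2-dimethoxybenzene (C#Cc1ccc(OC)c(OC)c1), using PdCl2(PPh3)2, CuI, Et3N, THF, rt, gives 4-bromo-2-[(3,4-dimethoxyphenyl)ethynyl]-6-methoxyphenol F2; the C–Br bond is untouched at rt.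
- Pd(II)-catalysed methoxycarbonylative heteroannulation of F2 (PdI2–thiourea, CBr4, Cs2CO3, CO 1 atm, MeOH, 40 °C) closes the furan ring and installs the C3 ester, giving 4.

Step 5. The free catecholate is air-sensitive. The 4-phenoxide of the C2 aryl group could open the C2–O bond through a quinone methide, and the C3 enolate could undergo retro-oxa-Michael opening; either pathway would erode ee. The fallback sets out from 9 and comes back at 11, separating epimerisation from deprotection so that no phenoxide is ever present.
- DBU (0.5 equiv) in dry toluene at rt epimerises C3 of the fully protected compound to methyl (2R,3R)-7-acetoxy-2-(3,4-diacetoxyphenyl)-5-[(E)-3-methoxy-3-oxoprop-1-en-1-yl]-2,3-dihydro-1-benzofuran-3-carboxylate F3.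
- Acid-catalysed methanolysis (AcCl 0.5 equiv in MeOH, generating HCl, 0 °C → rt) then removes the acetates under non-basic conditions to give 11.

**Further compounds**
F1 | step 1 | 4-bromo-2-iodo-6-methoxyphenol | COc1cc(Br)cc(I)c1O
F2 | step 1 | 4-bromo-2-[(3,4-dimethoxyphenyl)ethynyl]-6-methoxyphenol | COc1cc(Br)cc(C#Cc2ccc(OC)c(OC)c2)c1O
F0 | step 3 | none | none
F3 | step 5 | methyl (2R,3R)-7-acetoxy-2-(3,4-diacetoxyphenyl)-5-[(E)-3-methoxy-3-oxoprop-1-en-1-yl]-2,3-dihydro-1-benzofuran-3-carboxylate | COC(=O)/C=C/c1cc(OC(C)=O)c2c(c1)[C@@H](C(=O)OC)[C@H](c1ccc(OC(C)=O)c(OC(C)=O)c1)O2
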